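A small charge, the spring run's, reads higher in target at its highest reading than the bigger autumn charge, so the hunch of one top percentage does not hold on these two runs.

| flask | substrate | remark | time |
|---|---|---|---|
| spring | 0.060 M | run made earlier |  |
| autumn | 0.090 M | run made earlier |  |
| flask | 0.12 M |  | 30 h |

| run | time / h | target / % | substrate / % |
|---|---|---|---|
| spring | 0.833 | 24.9 | 35.9 |
| spring | 2.00 | 36.6 | 19.4 |
| spring | 5.00 | 40.3 | 12.2 |
| spring | 15.0 | 31.9 | 7.1 |
| spring | 40.0 | 14.1 | 3.1 |
| autumn | 0.833 | 23.7 | 30.7 |
| autumn | 2.00 | 34.0 | 18.2 |
| autumn | 5.00 | 34.9 | 9.3 |
| autumn | 15.0 | 22.3 | 5.4 |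
| autumn | 40.0 | 12.4 | 3.5 |

(each reading ± 1 percentage point)

* time up to 30 h at which target stands highest
* the amount of target, in percent of the substrate charged, at that time
* earliest time at which at least nineteen twentieths of that best amount are there
* latest time at which they still are

- in percentages every species weighs as the substrate in it: one homo dimer counts as two
- on the list of suspects stand: target <-> isomer of the product; 2 substrate -> homo dimer; isomer of the product <-> substrate; target -> over-reaction product; substrate <-> target

1. At the highest readings, both at 5.00 h, target stands at 40.3% in the spring run and 34.9% in the autumn run.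

2. The lost-to-kept ratio is everything that is not target at the top, divided by target. It reads 1.48 in spring and 1.87 in autumn, higher in autumn.

3. The apparent order in charge says how steeply that ratio climbs with charge, on logarithms of both. It comes to 0.568.

4. Carried from autumn to the flask, the ratio becomes 2.20, so this reckoning puts the flask's top near 31.3%.

5. The autumn target readings at 2.00 h and 5.00 h differ by 0.9 percentage points, under the scatter of 1 point, so this reckoning takes those two autumn times as a rough guide to the window asked for in the flask.

6. The forecast stands higher than this reckoning, with 32.5% at 3.6 h and a window from 2 h to 6.3 h, on “second-order dimerisation competing with first-order channels”.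

The flask gives 33.2% at 3.32 h, with the window from 2.04 h to 5.43 h.

    target ⇌ isomer of the product (K = 0.110, k = 6.90 × 10⁻⁴ min⁻¹)
    2 substrate → homo dimer (k = 0.120 M⁻¹ min⁻¹)
    isomer of the product ⇌ substrate (k = 0.0280 min⁻¹)
    target → over-reaction product (k = 4.70 × 10⁻⁴ min⁻¹)
    substrate ⇌ target (K = 3.70, k = 0.00910 min⁻¹)

At its top the flask has a lost-to-kept ratio of 2.01, below the 2.20 reckoned. Of the flask's turnover up to 30 h, half of the homo dimer step is done by 0.455 h and half of the over-reaction step by 11.5 h, later than the first, and the flask's target tops between those times, at 3.32 h. The same order carried to the neighbour charged with 0.30 M gives a top of 21.3%, and that neighbour's simulated best is 21.5%.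

The readings are simulated with constants of no real substance, noise included.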